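**Retrosynthetic overview**

- Ring B (the quinone) is not built. It is unveiled last by oxidative demethylation of a 2,4,5-trimethoxyphenyl group that comes from 2,4,5-trimethoxybenzaldehyde.
- Rings C and A are cut together at O1–C8a, C8–C8a and C4a–C5. This gives an acyclic (S)-δ-hydroxy β,β-dichlorovinyl ketone (O1, C2, C3, C4, C4a, C8a) and the γ-anion of methyl (E)-3-methoxy-2-methylpent-2-enoate (C5–C8, carrying both C-methyls and the 7-OMe).
- The hydroxy ketone is cut at C2–C3 by an enantioselective Mukaiyama aldol between the aldehyde and the silyl enol ether of 4,4-dichlorobut-3-en-2-one (from acetyl chloride and 1,1-dichloroethene). This sets C2; no bond to C2 is touched afterwards.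
- Forward order of ring formation: ring C, then ring A, both in the same flask; ring B is carried as the arene and oxidised at the end.

Assumption: in step 3 the (S,S) antipode of the bisphosphoramide catalyst (two P=O units, each carried by (S)-N,N'-dimethyl-1,1'-binaphthyl-2,2'-diamine, joined by a MeN(CH2)5NMe chain) is taken to direct attack to the Si face of the aldehyde; if the sense is the reverse, the mirror-image catalyst is used.

**Route**

Step 1
Reactants: 1 acetyl chloride; 2 1,1-dichloroethene
Product: 4 4,4-dichlorobut-3-en-2-one, via 4,4,4-trichlorobutan-2-one 3 (not isolated)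
Conditions: AlCl3 (1.1 equiv), CH2Cl2, 0 °C to rt; ice water; then aq. Na2CO3, 40 °C; distil
Reagents that add atoms: none
Why: Darzens–Nenitzescu acylation of the alkene (the acylium ion adds to the CH2 terminus and chloride caps the dichloro cation), then E1cB loss of HCl from the β-trichloromethyl ketone gives the conjugated dichlorovinyl ketone.

Step 2
Reactants: 4 4,4-dichlorobut-3-en-2-one
Product: 5 [(4,4-dichlorobuta-1,3-dien-2-yl)oxy]trimethylsilane
Conditions: LiN(SiMe3)2 (1.1 equiv), Me3SiCl (1.3 equiv), THF, −78 to 0 °C; pentane, filter, distil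
Reagents that add atoms: chlorotrimethylsilane, C[Si](C)(C)Cl
Why: Kinetic enolisation with in situ silyl trapping gives a single silyl enol ether because only the methyl group is enolisable, and the hindered amide does not add to the dichlorovinyl group.

Step 3
Reactants: 5 [(4,4-dichlorobuta-1,3-dien-2-yl)oxy]trimethylsilane; 6 2,4,5-trimethoxybenzaldehyde
Product: 8 (5S)-1,1-dichloro-5-hydroxy-5-(2,4,5-trimethoxyphenyl)pent-1-en-3-one, via O-trichlorosilyl aldolate 7 (not isolated)
Conditions: SiCl4 (1.5 equiv), (S,S)-bisphosphoramide catalyst (5 mol %), iPr2NEt (10 mol %), CH2Cl2, −78 °C; then sat. aq. NaHCO3, 0 °C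
Reagents that add atoms: none
Why: Lewis-base-catalysed, SiCl4-mediated Mukaiyama aldol in which the phosphoramide-bound trichlorosilyl cation activates the aldehyde and exposes its Si face to the enol ether, setting the carbinol centre (the later C2) as S, while the aldolate stays as its O-SiCl3 ether until work-up so the electron-rich benzylic alcohol neither eliminates nor cyclises.

Step 4
Reactants: 9 methyl 2-methyl-3-oxopentanoate
Product: 11 methyl (2E)-3-methoxy-2-methylpent-2-enoate, via methyl 3,3-dimethoxy-2-methylpentanoate 10 (not isolated)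
Conditions: HC(OMe)3 (2 equiv), H2SO4 (cat.), 25 °C; then TsOH (cat.), 120 °C, distil
Reagents that add atoms: trimethyl orthoformate, COC(OC)OC
Why: Acid-catalysed ketalisation followed by thermal loss of methanol (enol ether formation) gives the E isomer (ethyl cis to the ester) under equilibrating conditions, which is the geometry needed for γ-deprotonation and for the later ring closure.

Step 5
Reactants: 8 (5S)-1,1-dichloro-5-hydroxy-5-(2,4,5-trimethoxyphenyl)pent-1-en-3-one; 11 methyl (2E)-3-methoxy-2-methylpent-2-enoate
Product: 15 (2S)-5-hydroxy-7-methoxy-6,8-dimethyl-2-(2,4,5-trimethoxyphenyl)-2,3-dihydro-4H-chromen-4-one, via lithium dienolate of the enoate 12 (not isolated), via 6-chloropyranone 13 (not isolated), via pyranonyl pentenoate 14 (not isolated)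
Conditions: 8, LiN(SiMe3)2 (1.05 equiv), THF, −78 to −40 °C; cannulate into 12 [11 (2.3 equiv), LiN(iPr)2 (2.2 equiv), THF, −78 °C]; −78 to 0 °C; AcOH, −78 °C
Reagents that add atoms: none
Why: Proposed new method: the lithium alkoxide of 8 closes ring C by 6-endo oxa-Michael addition to the β,β-dichlorovinyl ketone with loss of chloride (13, a vinylogous acid chloride), the γ-carbon of dienolate 12 adds to the same carbon and expels the second chloride (14), a further equivalent of base removes the doubly vinylogous C–H next to the pyranone, and the resulting dienolate attacks the cis-placed ester through the pyranone α-carbon (Dieckmann), after which loss of methoxide and enolisation give aromatic ring A with OH, Me, OMe and Me in place, while no bond to C2 is made or broken so the S centre is carried through; the closest known reaction types are the Staunton–Weinreb Michael–Dieckmann annulation of ester-stabilised carbanions onto β-alkoxy pyranones, addition–elimination on β,β-dichlorovinyl ketones, and γ-attack of lithiated β-alkoxy crotonates.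

Step 6
Reactants: 15 (2S)-5-hydroxy-7-methoxy-6,8-dimethyl-2-(2,4,5-trimethoxyphenyl)-2,3-dihydro-4H-chromen-4-one
Product: 16 2-[(2S)-5-hydroxy-7-methoxy-6,8-dimethyl-4-oxo-3,4-dihydro-2H-chromen-2-yl]-5-methoxycyclohexa-2,5-diene-1,4-dione (CNP0208927.1)
Conditions: (NH4)2Ce(NO3)6 (2.5 equiv), MeCN–H2O (2:1), 0 °C, 10 min
Reagents that add atoms: water, O
Why: Oxidative demethylation by tetravalent cerium (reduced to trivalent cerium) proceeds through the radical cation of the most electron-rich ring and turns the para-related 2'- and 5'-methoxy groups into the quinone carbonyls while the 4'-OMe stays, whereas ring A is fully substituted, acyl-deactivated and chelated, and the acidic, base-free medium leaves C2 untouched.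

**Compound list**

1 | acetyl chloride | CC(=O)Cl | starting material
2 | 1,1-dichloroethene | C=C(Cl)Cl | starting material
3 | 4,4,4-trichlorobutan-2-one | CC(=O)CC(Cl)(Cl)Cl | intermediate
4 | 4,4-dichlorobut-3-en-2-one | CC(=O)C=C(Cl)Cl | intermediate
5 | [(4,4-dichlorobuta-1,3-dien-2-yl)oxy]trimethylsilane | C=C(O[Si](C)(C)C)C=C(Cl)Cl | intermediate
6 | 2,4,5-trimethoxybenzaldehyde | COc1cc(OC)c(C=O)cc1OC | starting material
7 | O-trichlorosilyl aldolate: (5S)-1,1-dichloro-5-[(trichlorosilyl)oxy]-5-(2,4,5-trimethoxyphenyl)pent-1-en-3-one | Cl[Si](Cl)(Cl)O[C@@H](CC(=O)C=C(Cl)Cl)c1cc(OC)c(OC)cc1OC | intermediate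
8 | (5S)-1,1-dichloro-5-hydroxy-5-(2,4,5-trimethoxyphenyl)pent-1-en-3-one | O[C@@H](CC(=O)C=C(Cl)Cl)c1cc(OC)c(OC)cc1OC | intermediate
9 | methyl 2-methyl-3-oxopentanoate | CCC(=O)C(C)C(=O)OC | starting material
10 | methyl 3,3-dimethoxy-2-methylpentanoate | CCC(OC)(OC)C(C)C(=O)OC | intermediate
11 | methyl (2E)-3-methoxy-2-methylpent-2-enoate | CO/C(CC)=C(\C)C(=O)OC | intermediate
12 | lithium dienolate of the enoate: lithium 1,3-dimethoxy-2-methylpenta-1,3-dien-1-olate (double-bond geometry not assigned) | [Li+].[O-]C(OC)=C(C)C(OC)=CC | intermediate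
13 | 6-chloropyranone: (2S)-6-chloro-2-(2,4,5-trimethoxyphenyl)-2,3-dihydro-4H-pyran-4-one | ClC1=CC(=O)C[C@H](O1)c1cc(OC)c(OC)cc1OC | intermediate
14 | pyranonyl pentenoate: methyl (2E)-3-methoxy-2-methyl-4-[(2S)-4-oxo-2-(2,4,5-trimethoxyphenyl)-3,4-dihydro-2H-pyran-6-yl]pent-2-enoate (both epimers at C4 of the pentenoate) | COC(=O)/C(C)=C(OC)\C(C)C1=CC(=O)C[C@H](O1)c1cc(OC)c(OC)cc1OC | intermediate
15 | (2S)-5-hydroxy-7-methoxy-6,8-dimethyl-2-(2,4,5-trimethoxyphenyl)-2,3-dihydro-4H-chromen-4-one | COc1cc(OC)c(cc1OC)[C@@H]1CC(=O)c2c(O)c(C)c(OC)c(C)c2O1 | intermediate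
16 | 2-[(2S)-5-hydroxy-7-methoxy-6,8-dimethyl-4-oxo-3,4-dihydro-2H-chromen-2-yl]-5-methoxycyclohexa-2,5-diene-1,4-dione | COC1=CC(=O)C([C@@H]2CC(=O)c3c(O)c(C)c(OC)c(C)c3O2)=CC1=O | target

**Step count**

Total steps: 6. Longest linear sequence: 5 steps (steps 1, 2, 3, 5, 6); step 4 is a one-step side branch.

**Steps most likely to fail, with fallbacks**

Step 5 (ring C and ring A cascade). The risks are deprotonation at C3 of 13 or 14 followed by E1cB opening of the C2–O bond (racemisation or decomposition), 1,2-addition of 12 to the ketone, and α- instead of γ-attack of the dienolate. The fallback sets out from 8 and 11 and returns at 15; it forms the two rings one after the other and makes the C8–C8a bond without strong base. Compound 8 is closed to the 6-chloropyranone 13, now isolated (LiN(SiMe3)2, 1.0 equiv, THF, −78 °C, then aq. NH4Cl). Compound 11 is converted into its silyl ketene acetal [(1,3-dimethoxy-2-methylpenta-1,3-dien-1-yl)oxy]trimethylsilane F1 (LiN(iPr)2, Me3SiCl, THF, −78 °C). F1 and 13 are joined by a Me3SiOTf-catalysed vinylogous Mukaiyama–Michael addition with loss of chloride (CH2Cl2, −78 °C, volatiles evaporated) to give 14, now isolated. Ring A is then closed on its own by Dieckmann cyclisation of 14 with NaN(SiMe3)2 (2.1 equiv, THF, −78 to −20 °C, AcOH quench), which gives 15.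

Step 3 (enantioselective aldol). The risks are the low nucleophilicity of the dichlorodiene silyl enol ether 5 towards an electron-rich aldehyde, an insufficient or opposite facial bias, and elimination of the benzylic alcohol on work-up. The fallback sets out from 4 and 6 and returns at 8; it sets the stereocentre by resolution instead of catalysis. The lithium enolate of 4 (LiN(iPr)2, THF, −78 °C) is added to 6 to give racemic 1,1-dichloro-5-hydroxy-5-(2,4,5-trimethoxyphenyl)pent-1-en-3-one F2. Kinetic resolution with immobilised Candida antarctica lipase B and vinyl acetate (tBuOMe, 30 °C) is expected, by the usual empirical selectivity rule for secondary carbinols, to acetylate the R alcohol to (1R)-5,5-dichloro-3-oxo-1-(2,4,5-trimethoxyphenyl)pent-4-en-1-yl acetate F3. The untouched S alcohol is 8 (at most 50 %), separated by chromatography.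

Step 6 (arene to quinone). The risks are over-oxidation of the phenolic ring A, formation of the ortho-quinone, and acid-promoted opening at C2. The fallback sets out from 15 and returns at 16; it replaces the chemical oxidant by anodic oxidation through a quinone bisketal. Constant-current electrolysis of 15 (platinum anode, LiClO4, 2,6-lutidine, MeOH, 0 °C) gives (2S)-5-hydroxy-7-methoxy-6,8-dimethyl-2-(3,3,4,6,6-pentamethoxycyclohexa-1,4-dien-1-yl)-2,3-dihydro-4H-chromen-4-one F4. Mild hydrolysis of the two ketals (aqueous AcOH, acetone, 20 °C) releases the methoxyquinone 16.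

**Further compounds**

F1 | step 5 | [(1,3-dimethoxy-2-methylpenta-1,3-dien-1-yl)oxy]trimethylsilane | CC=C(OC)C(C)=C(OC)O[Si](C)(C)C
F2 | step 3 | racemic 1,1-dichloro-5-hydroxy-5-(2,4,5-trimethoxyphenyl)pent-1-en-3-one | OC(CC(=O)C=C(Cl)Cl)c1cc(OC)c(OC)cc1OC
F3 | step 3 | (1R)-5,5-dichloro-3-oxo-1-(2,4,5-trimethoxyphenyl)pent-4-en-1-yl acetate | CC(=O)O[C@H](CC(=O)C=C(Cl)Cl)c1cc(OC)c(OC)cc1OC
F4 | step 6 | (2S)-5-hydroxy-7-methoxy-6,8-dimethyl-2-(3,3,4,6,6-pentamethoxycyclohexa-1,4-dien-1-yl)-2,3-dihydro-4H-chromen-4-one | COC1=CC(OC)(OC)C([C@@H]2CC(=O)c3c(O)c(C)c(OC)c(C)c3O2)=CC1(OC)OC
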